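We decide to count how many lifetimes of Q fit into the time in the vessel, and to reckon both set-ups by that one number.

| flask | X | time | remark |
|---|---|---|---|
| delta | 0.010 M | 2.0 min | a closed flask charged with all of it at once and left for 2.0 min |
| alpha | 0.010 M |  | a single well-mixed tank run continuously and read at steady state, 2.0 min in it on average |

    X + 2 Q → 3 Q (k1 = 490 /M²/s)
    X → Q (k2 = 9.9 × 10⁻⁵ /s)
    Q → L (k3 = 0.015 /s)

1. the set-up with the highest share of Q in all that became Q or L, at the outlet or at the end ("none" if the first two lie within 2 percentage points) (delta / alpha / none)
2. share of Q in all that became Q or L, at the outlet or at the end, delta
3. share of Q in all that became Q or L, at the outlet or at the end, alpha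

- a step written with two of one species runs at k times the square of its concentration and takes two of it each time
- the stated concentrations are those of everything mixed, before any reaction; amounts are the same in each set-up
- run time (delta): 2.0 min

Over 2.0 min in delta, we reckon that the plain step turns about 1.19% of the charge of X into Q, hardly any, so we treat its feed to Q as level. Feed against loss would hold Q near 0.660% of the charge. At that level the autocatalytic step adds 2.16% to the plain feed, hardly any, so in delta we set it aside.

Q turns into L at 0.9 /min, and over 2.0 min that gives 1.80 lifetimes. This is the turnover count, the rate constant of Q's loss times the time in the vessel, on average in the tank. The share asked for is the usual selectivity to Q. Our small table has two rows: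

- delta, closed flask: count 1.80, share 46.4%
- alpha, tank: count 1.80, share 35.7%

The count is the same in both rows, but the rule differs. In delta, with a level feed, the share is one minus e to the minus count, over the count. Q made early has aged through the whole run, while Q made last is fresh. In alpha, the balance of L makes L the count times Q, whatever feeds Q, so the share is one over one plus the count. Reading down the share column, delta stands 11 percentage points higher than alpha, more than the margin. We choose delta.

The forecast also named delta, with 46.4% and 35.7%, and wrote of the tank's balance of L that it stands “whichever steady state holds”. The simulation gives delta as best, with 46.4% for delta and 35.7% for alpha.

Now take the same closed flask as delta, read at 3.0 min, with amounts and temperature held. Its count rises from 1.80 to 2.70. The closed-flask row then gives a share of 34.5%. The simulated neighbour gives 34.6%, lower than delta's 46.4%. At that reading of the neighbour flask, X stands at 98.2% of the charge, Q at 0.617% and L at 1.17%.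

(The rate constants were chosen freely; the rest is arithmetic.)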